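**Retrosynthetic overview**

1. The strategy rests on the benzene ring being a para-hydroquinone (OH on C2 and C5 of the benzaldehyde) with CHO on C1 and the side-chain CH2 on C6 along one edge, and H on C3 and OMe on C4 along the other. The acetoxy-bearing carbinol oxygen sits two carbons from C6, so it can be bonded for a time to C5 as the oxygen of a 2,3-dihydrobenzofuran.
2. Late stage: target ⇐ bis-silyl aldehyde ⇐ quinone acetate ⇐ hydroxyalkyl methoxyquinone ⇐ oxidative aryl–O cleavage of a 2-undecyl-2,3-dihydrobenzofuran-5-ol.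
3. Key disconnection: the benzene ring and the fused dihydrofuran are cut together at C5–C6, C1–C2 and C2–C3. This leads back to a pentacarbonylchromium (1-methoxyvinyl)carbene whose alkoxy group is the homopropargylic carbinol (C2 is a CO ligand, C3 the vinyl CH2, C1 and C6 the alkyne carbons).
4. Carbene complex ⇐ chromium acylate (methyl vinyl ether + Cr(CO)6) + (R)-homopropargylic alcohol ⇐ (R)-1,2-epoxytridecane + silyl propargyl ether ⇐ (R)-epichlorohydrin + decyl Grignard reagent.
5. Ring order: the chain is built without rings; benzene and dihydrofuran close in one step; the dihydrofuran is reopened one step later. The only stereocentre comes from epichlorohydrin and its C–O bond is never broken.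

Key step: step 6

Remark: ring positions C1 to C6 are those of the target benzaldehyde (C1 bears CHO); the tethered carbene complex is assumed to be too labile for storage, so it is filtered cold and used at once.

**Route**

Step 1
Reactants: 1 1-bromodecane; 2 (R)-epichlorohydrin
Product: 4 (R)-1-chlorotridecan-2-ol, via decylmagnesium bromide 3 (not isolated)
Conditions: Mg, THF, rt to 40 °C; then CuI (10 mol %), 2, THF, −40 to −20 °C; aq. NH4Cl
Reagents that add atoms: none
Why: Copper-catalysed Grignard opening of the epoxide at its unsubstituted CH2 (SN2) is much faster than displacement of the primary chloride, and the stereocentre is not attacked, so its configuration is kept.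

Step 2
Reactants: 4 (R)-1-chlorotridecan-2-ol
Product: 5 (R)-2-undecyloxirane [(R)-1,2-epoxytridecane]
Conditions: NaOH (powder), Et2O, rt
Reagents that add atoms: none
Why: Intramolecular Williamson etherification of the chlorohydrin alkoxide displaces chloride at the CH2 carbon only, so the C–O bond of the stereocentre is retained and the (R) epoxide should result.

Step 3
Reactants: 6 tert-butyldimethyl(prop-2-yn-1-yloxy)silane; 5 (R)-2-undecyloxirane
Product: 8 (R)-1-(tert-butyldimethylsilyloxy)hexadec-2-yn-5-ol, via lithium acetylide 7 (not isolated)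
Conditions: n-BuLi, THF, −78 °C; BF3·OEt2, then 5, −78 °C; H2O
Reagents that add atoms: none
Why: Yamaguchi–Hirao alkynylation, in which the BF3-activated terminal epoxide is opened by the lithium acetylide at the CH2 carbon, leaves the carbinol stereocentre untouched.

Step 4
Reactants: 9 methyl vinyl ether; 10 chromium hexacarbonyl Cr(CO)6
Product: 13 tetramethylammonium pentacarbonyl(2-methoxyacryloyl)chromate Me4N[(CO)5Cr–C(O)C(OMe)=CH2], via 1-methoxyvinyllithium 11 (not isolated), via lithium acylate 12 (not isolated)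
Conditions: t-BuLi, THF, −78 to 0 °C; Cr(CO)6, THF, −78 °C to rt; Me4NBr, degassed H2O, 0 °C
Reagents that add atoms: tetramethylammonium bromide C[N+](C)(C)C.[Br-]
Why: This is the Fischer route to acylmetalates, in which the alpha-lithiated enol ether adds to a CO ligand of Cr(CO)6 and exchange of lithium for tetramethylammonium gives a salt that can be isolated and dried.

Step 5
Reactants: 13 tetramethylammonium pentacarbonyl(2-methoxyacryloyl)chromate; 8 (R)-1-(tert-butyldimethylsilyloxy)hexadec-2-yn-5-ol
Product: 15 pentacarbonyl{[(R)-1-(tert-butyldimethylsilyloxy)hexadec-2-yn-5-yloxy](1-methoxyvinyl)carbene}chromium, via acetoxycarbene complex 14 (not isolated)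
Conditions: AcBr (1.0 equiv), CH2Cl2, −40 °C; then 8, −40 to −10 °C; filtration through SiO2 (pentane/Et2O) below 0 °C
Reagents that add atoms: none
Why: O-acylation of the acylate gives a strongly electrophilic acyloxycarbene, and addition–elimination of the secondary alcohol at the carbene carbon (acyloxy/alkoxy exchange, established for alkenyl complexes and secondary alcohols) installs the tether without touching the carbinol C–O bond.

Step 6
Reactants: 15 pentacarbonyl{[(R)-1-(tert-butyldimethylsilyloxy)hexadec-2-yn-5-yloxy](1-methoxyvinyl)carbene}chromium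
Product: 17 (R)-4-[(tert-butyldimethylsilyloxy)methyl]-7-methoxy-2-undecyl-2,3-dihydrobenzofuran-5-ol, via arene tricarbonylchromium complex 16 (not isolated)
Conditions: THF (0.005 M), 50 °C, Ar; then air, MeCN, rt
Reagents that add atoms: none
Why: Intramolecular Dötz benzannulation of an alkenyl(alkoxy)carbene complex that carries its alkyne on the alkoxy group, a known reaction type: warming expels one CO, the tethered alkyne coordinates and inserts into the Cr=C bond, a CO ligand inserts to give a chromium-bound dienylketene, and 6π electrocyclisation onto the vinyl CH2 followed by tautomerisation gives the phenol as its Cr(CO)3 complex, which air then demetalates. The dihydrofuran ring closes in the insertion step by bonding of the carbene carbon (C5) to the proximal alkyne carbon (C6), a five-membered closure with the new alkene endocyclic, which also holds the new carbene carbon and the methoxyvinyl group cis as the later ring closure requires. The benzene ring closes by CO insertion (C1–C2) and then by the 6π electrocyclisation (C2–C3). No stereocentre is created, and the existing carbinol centre is only a spectator because its C–O bond is not touched. The selectivity needed is regiocontrol in the insertion of an internal alkyne whose two CH2 substituents are alike in size; it is secured entirely by the O–CH–CH2 tether, which can deliver only the proximal alkyne carbon to the carbene carbon, while high dilution suppresses intermolecular insertion.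

Step 7
Reactants: 17 (R)-4-[(tert-butyldimethylsilyloxy)methyl]-7-methoxy-2-undecyl-2,3-dihydrobenzofuran-5-ol
Product: 18 2-[(tert-butyldimethylsilyloxy)methyl]-3-[(R)-2-hydroxytridecyl]-5-methoxy-1,4-benzoquinone
Conditions: PhI(OAc)2, MeCN/H2O (4:1), 0 °C
Reagents that add atoms: water O
Why: Two-electron oxidation of the para-alkoxyphenol by the trivalent iodine reagent gives an oxocarbenium ion at the ring carbon bearing the dihydrofuran oxygen, water adds there, and collapse of the hemiketal to the para-quinone (oxidative dealkylation) cleaves the aryl–O bond, so the carbinol should be released with its configuration intact.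

Step 8
Reactants: 18 2-[(tert-butyldimethylsilyloxy)methyl]-3-[(R)-2-hydroxytridecyl]-5-methoxy-1,4-benzoquinone
Product: 19 (R)-1-{2-[(tert-butyldimethylsilyloxy)methyl]-5-methoxy-3,6-dioxocyclohexa-1,4-dien-1-yl}tridecan-2-yl acetate
Conditions: Ac2O, pyridine, DMAP (cat.), CH2Cl2, 0 °C
Reagents that add atoms: acetic anhydride CC(=O)OC(C)=O
Why: Nucleophile-catalysed O-acylation of the only hydroxyl group is a standard esterification that does not touch the carbinol C–O bond, and the short reaction time at 0 °C limits attack of the amines on the methoxyquinone.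

Step 9
Reactants: 19 (R)-1-{2-[(tert-butyldimethylsilyloxy)methyl]-5-methoxy-3,6-dioxocyclohexa-1,4-dien-1-yl}tridecan-2-yl acetate
Product: 20 (R)-1-{2-[(tert-butyldimethylsilyloxy)methyl]-3,6-dihydroxy-5-methoxyphenyl}tridecan-2-yl acetate
Conditions: Na2S2O4, EtOAc/H2O, rt, Ar
Reagents that add atoms: none
Why: Dithionite reduction of a quinone to its hydroquinone is selective and should leave the silyl ether and the acetate unchanged.

Step 10
Reactants: 20 (R)-1-{2-[(tert-butyldimethylsilyloxy)methyl]-3,6-dihydroxy-5-methoxyphenyl}tridecan-2-yl acetate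
Product: 21 (R)-1-{3,6-bis(tert-butyldimethylsilyloxy)-2-[(tert-butyldimethylsilyloxy)methyl]-5-methoxyphenyl}tridecan-2-yl acetate
Conditions: TBSCl, imidazole, DMF, rt, Ar (crude 20 used at once)
Reagents that add atoms: tert-butyldimethylsilyl chloride CC(C)(C)[Si](C)(C)Cl
Why: Imidazole-promoted silylation of both phenols is standard silyl ether formation and removes the air-sensitive free hydroquinone before the benzylic carbon is oxidised.

Step 11
Reactants: 21 (R)-1-{3,6-bis(tert-butyldimethylsilyloxy)-2-[(tert-butyldimethylsilyloxy)methyl]-5-methoxyphenyl}tridecan-2-yl acetate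
Product: 22 (R)-1-[3,6-bis(tert-butyldimethylsilyloxy)-2-(hydroxymethyl)-5-methoxyphenyl]tridecan-2-yl acetate
Conditions: AcOH/THF/H2O (3:1:1), rt
Reagents that add atoms: none
Why: Acid-catalysed hydrolysis cleaves a primary alkyl silyl ether much faster than aryl silyl ethers, whose oxygen is less basic, and the aqueous (alcohol-free) medium avoids solvolytic etherification of the electron-rich benzylic position.

Step 12
Reactants: 22 (R)-1-[3,6-bis(tert-butyldimethylsilyloxy)-2-(hydroxymethyl)-5-methoxyphenyl]tridecan-2-yl acetate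
Product: 23 (R)-1-[3,6-bis(tert-butyldimethylsilyloxy)-2-formyl-5-methoxyphenyl]tridecan-2-yl acetate
Conditions: Dess–Martin periodinane, pyridine, CH2Cl2, 0 °C to rt
Reagents that add atoms: none
Why: Dess–Martin oxidation takes a primary benzylic alcohol to the aldehyde under buffered conditions that should spare the aryl silyl ethers and the acetate, and the silyl groups keep the hydroquinone from being oxidised.

Step 13
Reactants: 23 (R)-1-[3,6-bis(tert-butyldimethylsilyloxy)-2-formyl-5-methoxyphenyl]tridecan-2-yl acetate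
Product: 24 (R)-1-(2-formyl-3,6-dihydroxy-5-methoxyphenyl)tridecan-2-yl acetate (target CNP0112378.1)
Conditions: TBAF, AcOH (1:1), THF, 0 °C, Ar
Reagents that add atoms: none
Why: Fluoride cleaves aryl silyl ethers rapidly through Si–F bond formation, and the acetic acid buffer keeps the phenols protonated so that the secondary acetate should neither hydrolyse nor migrate.

**Compound list**

1 | 1-bromodecane | CCCCCCCCCCBr | starting material
2 | (R)-epichlorohydrin | ClC[C@H]1CO1 | starting material
3 | decylmagnesium bromide | CCCCCCCCCC[Mg]Br | intermediate (not isolated)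
4 | (R)-1-chlorotridecan-2-ol | CCCCCCCCCCC[C@@H](O)CCl | intermediate
5 | (R)-2-undecyloxirane [(R)-1,2-epoxytridecane] | CCCCCCCCCCC[C@@H]1CO1 | intermediate
6 | tert-butyldimethyl(prop-2-yn-1-yloxy)silane | C#CCO[Si](C)(C)C(C)(C)C | starting material
7 | 3-(tert-butyldimethylsilyloxy)prop-1-ynyllithium | [Li]C#CCO[Si](C)(C)C(C)(C)C | intermediate (not isolated)
8 | (R)-1-(tert-butyldimethylsilyloxy)hexadec-2-yn-5-ol | CCCCCCCCCCC[C@H](CC#CCO[Si](C)(C)C(C)(C)C)O | intermediate
9 | methyl vinyl ether | COC=C | starting material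
10 | chromium hexacarbonyl Cr(CO)6 | [C-]#[O+].[C-]#[O+].[C-]#[O+].[C-]#[O+].[C-]#[O+].[C-]#[O+].[Cr] | starting material
11 | 1-methoxyvinyllithium | [Li]C(=C)OC | intermediate (not isolated)
12 | lithium pentacarbonyl(2-methoxyacryloyl)chromate Li[(CO)5Cr–C(O)C(OMe)=CH2] | C=C(OC)C([O-])=[Cr].[C-]#[O+].[C-]#[O+].[C-]#[O+].[C-]#[O+].[C-]#[O+].[Li+] | intermediate (not isolated)
13 | tetramethylammonium pentacarbonyl(2-methoxyacryloyl)chromate Me4N[(CO)5Cr–C(O)C(OMe)=CH2] | C=C(OC)C([O-])=[Cr].[C-]#[O+].[C-]#[O+].[C-]#[O+].[C-]#[O+].[C-]#[O+].C[N+](C)(C)C | intermediate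
14 | pentacarbonyl[acetoxy(1-methoxyvinyl)carbene]chromium (CO)5Cr=C(OAc)C(OMe)=CH2 | C=C(OC)C(OC(C)=O)=[Cr].[C-]#[O+].[C-]#[O+].[C-]#[O+].[C-]#[O+].[C-]#[O+] | intermediate (not isolated)
15 | pentacarbonyl{[(R)-1-(tert-butyldimethylsilyloxy)hexadec-2-yn-5-yloxy](1-methoxyvinyl)carbene}chromium | CCCCCCCCCCC[C@H](CC#CCO[Si](C)(C)C(C)(C)C)OC(=[Cr])C(=C)OC.[C-]#[O+].[C-]#[O+].[C-]#[O+].[C-]#[O+].[C-]#[O+] | intermediate
16 | tricarbonylchromium arene complex of 17, (arene)Cr(CO)3 | CCCCCCCCCCC[C@@H]1Cc2c(O1)c(OC)cc(O)c2CO[Si](C)(C)C(C)(C)C.[Cr].[C-]#[O+].[C-]#[O+].[C-]#[O+] | intermediate (not isolated)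
17 | (R)-4-[(tert-butyldimethylsilyloxy)methyl]-7-methoxy-2-undecyl-2,3-dihydrobenzofuran-5-ol | CCCCCCCCCCC[C@@H]1Cc2c(O1)c(OC)cc(O)c2CO[Si](C)(C)C(C)(C)C | intermediate
18 | 2-[(tert-butyldimethylsilyloxy)methyl]-3-[(R)-2-hydroxytridecyl]-5-methoxy-1,4-benzoquinone | CCCCCCCCCCC[C@H](CC1=C(CO[Si](C)(C)C(C)(C)C)C(=O)C=C(OC)C1=O)O | intermediate
19 | (R)-1-{2-[(tert-butyldimethylsilyloxy)methyl]-5-methoxy-3,6-dioxocyclohexa-1,4-dien-1-yl}tridecan-2-yl acetate | CCCCCCCCCCC[C@H](CC1=C(CO[Si](C)(C)C(C)(C)C)C(=O)C=C(OC)C1=O)OC(C)=O | intermediate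
20 | (R)-1-{2-[(tert-butyldimethylsilyloxy)methyl]-3,6-dihydroxy-5-methoxyphenyl}tridecan-2-yl acetate | CCCCCCCCCCC[C@H](Cc1c(O)c(OC)cc(O)c1CO[Si](C)(C)C(C)(C)C)OC(C)=O | intermediate
21 | (R)-1-{3,6-bis(tert-butyldimethylsilyloxy)-2-[(tert-butyldimethylsilyloxy)methyl]-5-methoxyphenyl}tridecan-2-yl acetate | CCCCCCCCCCC[C@H](Cc1c(O[Si](C)(C)C(C)(C)C)c(OC)cc(O[Si](C)(C)C(C)(C)C)c1CO[Si](C)(C)C(C)(C)C)OC(C)=O | intermediate
22 | (R)-1-[3,6-bis(tert-butyldimethylsilyloxy)-2-(hydroxymethyl)-5-methoxyphenyl]tridecan-2-yl acetate | CCCCCCCCCCC[C@H](Cc1c(O[Si](C)(C)C(C)(C)C)c(OC)cc(O[Si](C)(C)C(C)(C)C)c1CO)OC(C)=O | intermediate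
23 | (R)-1-[3,6-bis(tert-butyldimethylsilyloxy)-2-formyl-5-methoxyphenyl]tridecan-2-yl acetate | CCCCCCCCCCC[C@H](Cc1c(O[Si](C)(C)C(C)(C)C)c(OC)cc(O[Si](C)(C)C(C)(C)C)c1C=O)OC(C)=O | intermediate
24 | (R)-1-(2-formyl-3,6-dihydroxy-5-methoxyphenyl)tridecan-2-yl acetate (CNP0112378.1) | CCCCCCCCCCC[C@H](Cc1c(O)c(OC)cc(O)c1C=O)OC(C)=O | target

**Step count and risks**

Total step count: 13. Longest linear sequence: 12 steps (steps 1 to 3 and 5 to 13; step 4 is the side branch).

Steps most likely to fail:

Step 6 (ring construction). After CO loss the short tether may not let the alkyne reach the metal in the orientation needed for insertion. The 1-methoxyvinyl complex may also decompose, or the sequence may be diverted at the vinylketene stage to cyclobutenone-type or oligomeric products before the ring aromatises. The fallback abandons chromium and takes the ring from an existing arene, attaching the side chain by directed ortho-metalation. It sets out from epoxide 5 and comes back to the route at quinone 19. Commercial 2,4,5-trimethoxybenzoic acid is converted ((COCl)2, then Et2NH) into N,N-diethyl-2,4,5-trimethoxybenzamide F1. Lithiation at the position flanked by the amide and a methoxy group (s-BuLi, TMEDA, THF, −78 °C) and opening of 5 in the presence of BF3·OEt2 should give N,N-diethyl-2-[(R)-2-hydroxytridecyl]-3,4,6-trimethoxybenzamide F2. Acid (TsOH, toluene, heat) lactonises this to (R)-5,6,8-trimethoxy-3-undecylisochroman-1-one F3. LiAlH4 reduction should give (R)-1-[2-(hydroxymethyl)-3,5,6-trimethoxyphenyl]tridecan-2-ol F4. Silylation of the primary hydroxyl (TBSCl, imidazole, DMF, 0 °C) gives (R)-1-{2-[(tert-butyldimethylsilyloxy)methyl]-3,5,6-trimethoxyphenyl}tridecan-2-ol F5, and acetylation (Ac2O, pyridine) gives (R)-1-{2-[(tert-butyldimethylsilyloxy)methyl]-3,5,6-trimethoxyphenyl}tridecan-2-yl acetate F6. Oxidative demethylation of the para-dimethoxy pair with (NH4)2Ce(NO3)6 in aqueous MeCN at 0 °C should then give 19, the third methoxy group remaining as the quinone methyl ether.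

Step 5 (assembly of the tethered carbene). Attack of the hindered secondary alcohol on the acetoxycarbene may be slower than decomposition of that complex. The alcohol may add to the vinyl terminus instead of the carbene carbon, or the product may cyclise and oligomerise during concentration. The fallback gives up the tether and runs an intermolecular benzannulation in which regiocontrol comes from the size difference of the two alkyne substituents. It sets out from acylate 13 and epoxide 5 and comes back at target 24. O-Methylation of 13 (Me3OBF4, CH2Cl2, 0 °C) gives pentacarbonyl[methoxy(1-methoxyvinyl)carbene]chromium F7. Epoxide 5 is opened with lithiated 3,3-diethoxyprop-1-yne (n-BuLi, BF3·OEt2, THF, −78 °C) to give (R)-1,1-diethoxyhexadec-2-yn-5-ol F8, which is acetylated (Ac2O, pyridine, DMAP) to (R)-1,1-diethoxyhexadec-2-yn-5-yl acetate F9. Dötz benzannulation of F7 with F9 (THF, 50 °C) should place the branched acetal carbon next to the new phenol and give (R)-1-[2-(diethoxymethyl)-3-hydroxy-5,6-dimethoxyphenyl]tridecan-2-yl acetate F10. Regiocontrol here is expected to be incomplete, so the isomer would have to be removed by chromatography. (NH4)2Ce(NO3)6 in aqueous MeCN oxidises the para-methoxyphenol and hydrolyses the acetal to (R)-1-(2-formyl-5-methoxy-3,6-dioxocyclohexa-1,4-dien-1-yl)tridecan-2-yl acetate F11, which is reduced at once with Na2S2O4 to 24.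

Step 11 (selective desilylation). The aryl silyl ethers may be lost in part, a silyl group may migrate to the freed benzylic oxygen, or the electron-rich benzylic position may ionise before the primary silyl ether is fully hydrolysed. The fallback protects the phenols as acetates instead of silyl ethers, so that fluoride meets only one silyl group and the last step distinguishes aryl from alkyl acetates. It sets out from hydroquinone 20 and comes back at target 24. Acetylation (Ac2O, pyridine) gives (R)-1-{3,6-diacetoxy-2-[(tert-butyldimethylsilyloxy)methyl]-5-methoxyphenyl}tridecan-2-yl acetate F12. HF·pyridine (THF, 0 °C) removes the silyl group to give (R)-1-[3,6-diacetoxy-2-(hydroxymethyl)-5-methoxyphenyl]tridecan-2-yl acetate F13, which is oxidised without delay (Dess–Martin periodinane) to (R)-1-(3,6-diacetoxy-2-formyl-5-methoxyphenyl)tridecan-2-yl acetate F14. Brief methanolysis (K2CO3 cat., MeOH, 0 °C) should cleave the two aryl acetates much faster than the secondary alkyl acetate and give 24.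

**Further compounds**

F1 | step 6 | N,N-diethyl-2,4,5-trimethoxybenzamide | CCN(CC)C(=O)c1cc(OC)c(OC)cc1OC
F2 | step 6 | N,N-diethyl-2-[(R)-2-hydroxytridecyl]-3,4,6-trimethoxybenzamide | CCCCCCCCCCC[C@H](Cc1c(OC)c(OC)cc(OC)c1C(=O)N(CC)CC)O
F3 | step 6 | (R)-5,6,8-trimethoxy-3-undecylisochroman-1-one | CCCCCCCCCCC[C@@H]1Cc2c(OC)c(OC)cc(OC)c2C(=O)O1
F4 | step 6 | (R)-1-[2-(hydroxymethyl)-3,5,6-trimethoxyphenyl]tridecan-2-ol | CCCCCCCCCCC[C@H](Cc1c(OC)c(OC)cc(OC)c1CO)O
F5 | step 6 | (R)-1-{2-[(tert-butyldimethylsilyloxy)methyl]-3,5,6-trimethoxyphenyl}tridecan-2-ol | CCCCCCCCCCC[C@H](Cc1c(OC)c(OC)cc(OC)c1CO[Si](C)(C)C(C)(C)C)O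
F6 | step 6 | (R)-1-{2-[(tert-butyldimethylsilyloxy)methyl]-3,5,6-trimethoxyphenyl}tridecan-2-yl acetate | CCCCCCCCCCC[C@H](Cc1c(OC)c(OC)cc(OC)c1CO[Si](C)(C)C(C)(C)C)OC(C)=O
F7 | step 5 | pentacarbonyl[methoxy(1-methoxyvinyl)carbene]chromium (CO)5Cr=C(OMe)C(OMe)=CH2 | C=C(OC)C(OC)=[Cr].[C-]#[O+].[C-]#[O+].[C-]#[O+].[C-]#[O+].[C-]#[O+]
F8 | step 5 | (R)-1,1-diethoxyhexadec-2-yn-5-ol | CCCCCCCCCCC[C@H](CC#CC(OCC)OCC)O
F9 | step 5 | (R)-1,1-diethoxyhexadec-2-yn-5-yl acetate | CCCCCCCCCCC[C@H](CC#CC(OCC)OCC)OC(C)=O
F10 | step 5 | (R)-1-[2-(diethoxymethyl)-3-hydroxy-5,6-dimethoxyphenyl]tridecan-2-yl acetate | CCCCCCCCCCC[C@H](Cc1c(OC)c(OC)cc(O)c1C(OCC)OCC)OC(C)=O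
F11 | step 5 | (R)-1-(2-formyl-5-methoxy-3,6-dioxocyclohexa-1,4-dien-1-yl)tridecan-2-yl acetate | CCCCCCCCCCC[C@H](CC1=C(C=O)C(=O)C=C(OC)C1=O)OC(C)=O
F12 | step 11 | (R)-1-{3,6-diacetoxy-2-[(tert-butyldimethylsilyloxy)methyl]-5-methoxyphenyl}tridecan-2-yl acetate | CCCCCCCCCCC[C@H](Cc1c(OC(C)=O)c(OC)cc(OC(C)=O)c1CO[Si](C)(C)C(C)(C)C)OC(C)=O
F13 | step 11 | (R)-1-[3,6-diacetoxy-2-(hydroxymethyl)-5-methoxyphenyl]tridecan-2-yl acetate | CCCCCCCCCCC[C@H](Cc1c(OC(C)=O)c(OC)cc(OC(C)=O)c1CO)OC(C)=O
F14 | step 11 | (R)-1-(3,6-diacetoxy-2-formyl-5-methoxyphenyl)tridecan-2-yl acetate | CCCCCCCCCCC[C@H](Cc1c(OC(C)=O)c(OC)cc(OC(C)=O)c1C=O)OC(C)=O
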